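## Retrosynthetic overview

1. Target 28 comes from the ten-membered epoxy alcohol 25 by angeloylation of the C1 hydroxyl (last step).
2. 25 comes from the acyclic epoxy alkenyl iodide 23 by closing C4–C5 in a one-pot hydroboration / intramolecular B-alkyl Suzuki–Miyaura coupling (the new step; it forms the cyclodecene ring).
3. 23 comes from allylic alcohol 22 by matched Sharpless epoxidation (oxirane ring, C9 and C10); 22 comes from enal 15 and (Z)-allylboronate 18 (C7–C8 bond, C7 and C8 stereocentres).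
4. 15 comes from prenol by PMB protection, SeO2 oxidation (E-C9=C10), asymmetric propargylation (C1), alkyne methylation and hydrozirconation–iodination (E-C3=C4).
5. Ring order: oxirane first (step 13), then the ten-membered carbocycle (step 14).

Assumption: the side chain in the SMILES is the (Z)-2-methylbut-2-enoate (angelate); ring carbons are called C1 (angelate carbon), C2, C3=C4(Me), C5, C6, C7 (iPr), C8 (OAc), C9 and C10 (Me) (epoxide) in all intermediates; reagents without a number are bought.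

## Route

Step 1
Reactants: 1 3-methylbut-2-en-1-ol (prenol)
Product: 3 1-methoxy-4-{[(3-methylbut-2-en-1-yl)oxy]methyl}benzene (PMB prenyl ether), via sodium prenoxide 2 (not isolated)
Conditions: NaH, THF/DMF, 0 °C; 4-methoxybenzyl chloride, Bu4NI (cat.), 0 °C → rt
Reagents that add atoms: 4-methoxybenzyl chloride, COc1ccc(CCl)cc1
Why: Williamson ether synthesis (SN2 of the alkoxide on the benzylic chloride) masks the future C8 oxygen as a PMB ether that can later be removed oxidatively beside a silyl ether.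

Step 2
Reactants: 3 PMB prenyl ether
Product: 5 (2E)-4-[(4-methoxybenzyl)oxy]-2-methylbut-2-enal, via allylic alcohol 4 (not isolated)
Conditions: SeO2 (1.5 equiv), 1,4-dioxane, 80 °C
Reagents that add atoms: selenium dioxide, O=[Se]=O
Why: Riley allylic oxidation (ene reaction, then [2,3]-sigmatropic shift) attacks only the methyl group trans to the chain and runs on to the aldehyde, which fixes the (E) geometry of the later C9=C10 unit (C8 and C1 trans).

Step 3
Reactants: 5 enal; 6 allenylboronic acid pinacol ester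
Product: 8 (4R,5E)-7-[(4-methoxybenzyl)oxy]-5-methylhept-5-en-1-yn-4-ol, via pinacol borate ester 7 (not isolated)
Conditions: 6 (1.5 equiv), (R)-TRIP [(R)-3,3'-bis(2,4,6-triisopropylphenyl)-1,1'-binaphthyl-2,2'-diyl hydrogen phosphate] (5 mol %), 4 Å MS, toluene, −20 °C; aq. NaHCO3 work-up
Reagents that add atoms: none
Why: Chiral phosphoric acid-catalysed allenylboration (SE2' carbonyl propargylation through a six-membered chair transition state in which the acid hydrogen-bonds to a boronate oxygen and its P=O binds the formyl hydrogen); the (R)-acid is expected to deliver the propargyl group to the Re face of the enal, setting C1 as R.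

Step 4
Reactants: 8 homopropargylic alcohol
Product: 9 tert-butyl{[(4R,5E)-7-[(4-methoxybenzyl)oxy]-5-methylhept-5-en-1-yn-4-yl]oxy}dimethylsilane
Conditions: TBSCl, imidazole, DMF, rt
Reagents that add atoms: tert-butyldimethylsilyl chloride, CC(C)(C)[Si](C)(C)Cl
Why: Standard imidazole-promoted silylation protects the C1 hydroxyl through the organometallic steps that follow.

Step 5
Reactants: 9 TBS ether
Product: 11 tert-butyl{[(2E,4R)-1-[(4-methoxybenzyl)oxy]-3-methyloct-2-en-6-yn-4-yl]oxy}dimethylsilane, via lithium acetylide 10 (not isolated)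
Conditions: n-BuLi, THF, −78 °C; MeI, −78 °C → rt
Reagents that add atoms: iodomethane, CI
Why: Deprotonation of the terminal alkyne and SN2 methylation of the acetylide install the carbon that becomes the C4 methyl group.

Step 6
Reactants: 11 methyl alkyne
Product: 13 tert-butyl{[(2E,4R,6E)-7-iodo-1-[(4-methoxybenzyl)oxy]-3-methylocta-2,6-dien-4-yl]oxy}dimethylsilane, via alkenylzirconocene chloride 12 (not isolated)
Conditions: Cp2Zr(H)Cl (2.5 equiv), THF, 50 °C; I2, 0 °C
Reagents that add atoms: iodine, II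
Why: Syn hydrozirconation of the internal alkyne places zirconium on the less hindered, methyl-bearing carbon after equilibration with excess hydride, and iodinolysis with retention gives the (E)-alkenyl iodide (iodine trans to C2), which fixes the C3=C4 geometry.

Step 7
Reactants: 13 PMB ether
Product: 14 (2E,4R,6E)-4-[(tert-butyldimethylsilyl)oxy]-7-iodo-3-methylocta-2,6-dien-1-ol
Conditions: DDQ, CH2Cl2/pH 7 buffer, 0 °C
Reagents that add atoms: none
Why: Oxidative PMB cleavage (benzylic hydride abstraction by DDQ, then hydrolysis of the oxocarbenium ion) frees the primary allylic alcohol and leaves the TBS ether and the alkenyl iodide untouched.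

Step 8
Reactants: 14 allylic alcohol
Product: 15 (2E,4R,6E)-4-[(tert-butyldimethylsilyl)oxy]-7-iodo-3-methylocta-2,6-dienal
Conditions: MnO2, CH2Cl2, rt
Reagents that add atoms: none
Why: MnO2 oxidises the primary allylic alcohol selectively to the enal without E/Z isomerisation.

Step 9
Reactants: 16 4-methylpenta-1,3-diene; 17 pinacolborane
Product: 18 4,4,5,5-tetramethyl-2-[(2Z)-4-methylpent-2-en-1-yl]-1,3,2-dioxaborolane
Conditions: Ni(cod)2 (2.5 mol %), PCy3 (2.5 mol %), toluene, rt
Reagents that add atoms: none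
Why: Nickel-catalysed 1,4-hydroboration of a 1,3-diene: the s-cis-bound diene gives a π-allyl nickel intermediate that puts boron on the unsubstituted terminus and hydrogen on the dimethyl terminus, giving the (Z)-allylboronate needed for syn selectivity in step 10.

Step 10
Reactants: 15 enal; 18 (Z)-allylboronate
Product: 20 (3R,4S,5E,7R,9E)-7-[(tert-butyldimethylsilyl)oxy]-10-iodo-6-methyl-3-(propan-2-yl)undeca-1,5,9-trien-4-ol, via pinacol borate ester 19 (not isolated)
Conditions: 18 (1.5 equiv), (S)-TRIP [(S)-3,3'-bis(2,4,6-triisopropylphenyl)-1,1'-binaphthyl-2,2'-diyl hydrogen phosphate] (10 mol %), 4 Å MS, toluene, −30 °C → rt; aq. NaHCO3 work-up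
Reagents that add atoms: none
Why: Chiral phosphoric acid-catalysed allylboration through a closed Zimmerman–Traxler chair: the (Z)-γ-isopropyl group is axial, so the C7/C8 syn adduct forms, and the (S)-acid directs attack to the Si face of the aldehyde, which sets C8 (S) and C7 in the configuration of the target (C7 is R by CIP while C6 is vinylic and becomes S after ring closure).

Step 11
Reactants: 20 homoallylic alcohol
Product: 21 (3R,4S,5E,7R,9E)-7-[(tert-butyldimethylsilyl)oxy]-10-iodo-6-methyl-3-(propan-2-yl)undeca-1,5,9-trien-4-yl acetate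
Conditions: Ac2O, pyridine, DMAP (cat.), CH2Cl2, 0 °C → rt
Reagents that add atoms: acetic anhydride, CC(=O)OC(C)=O
Why: DMAP-catalysed acylation installs the C8 acetate of the target without touching a stereocentre.

Step 12
Reactants: 21 acetate
Product: 22 (3R,4S,5E,7R,9E)-7-hydroxy-10-iodo-6-methyl-3-(propan-2-yl)undeca-1,5,9-trien-4-yl acetate
Conditions: HF·pyridine, pyridine, THF, 0 °C → rt
Reagents that add atoms: none
Why: Buffered fluoride desilylation frees the C1 allylic alcohol and leaves the acetate and the alkenyl iodide intact.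

Step 13
Reactants: 22 allylic alcohol
Product: 23 (1S,2R)-1-{(2R,3R)-3-[(1R,3E)-1-hydroxy-4-iodopent-3-en-1-yl]-3-methyloxiran-2-yl}-2-(propan-2-yl)but-3-en-1-yl acetate
Conditions: Ti(OiPr)4 (10 mol %), D-(−)-diisopropyl tartrate (15 mol %), t-BuOOH (2 equiv), 4 Å MS, CH2Cl2, −20 °C
Reagents that add atoms: tert-butyl hydroperoxide, CC(C)(C)OO
Why: Sharpless asymmetric epoxidation touches only the C9=C10 olefin of the allylic alcohol; D-(−)-tartrate is the matched ligand for the (R)-carbinol (the fast-reacting enantiomer in the kinetic-resolution sense), so the erythro epoxy alcohol with C9 (R) and C10 (R) forms, while any material with the wrong C1 configuration reacts slowly and is left behind.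

Step 14
Reactants: 23 acyclic epoxy alkenyl iodide
Product: 25 (1R,2R,4E,8S,9S,10R)-2-hydroxy-1,5-dimethyl-8-(propan-2-yl)-11-oxabicyclo[8.1.0]undec-4-en-9-yl acetate, via bis(9-BBN) adduct 24 (not isolated)
Conditions: 9-BBN-H (2.5 equiv), THF, 0 °C → rt, 3 h; then added over 12 h to Pd(dppf)Cl2 (20 mol %), AsPh3 (40 mol %), Cs2CO3 (3 equiv), degassed DMF/THF/H2O, rt, final 1 mM
Reagents that add atoms: none
Why: Proposed new method: one-pot hydroboration / intramolecular B-alkyl Suzuki–Miyaura coupling used to close a ten-membered (E)-cycloalkene; 9-BBN-H adds anti-Markovnikov to the only monosubstituted alkene (and transiently borylates the C1 hydroxyl), zerovalent palladium inserts into the C4–I bond with retention, the hydroxide-activated alkylborane transfers the primary C5 carbon within the molecule to give an eleven-membered palladacycle, and the wide-bite-angle dppf ligand drives C(sp2)–C(sp3) reductive elimination ahead of β-hydride elimination, so the C4–C5 bond and the germacrane ring form with the olefin geometry already locked in the alkenyl iodide and no stereocentre touched; the rigid trans-epoxide, the (E)-alkene and the contiguous C7–C1 substituents fold the chain, and slow addition at 1 mM suppresses oligomers; the closest known reaction type is the intermolecular B-alkyl Suzuki–Miyaura coupling and its macrocyclising use for rings of twelve or more atoms, which to my knowledge has not been shown for a strained ten-membered (E)-cycloalkene.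

Step 15
Reactants: 25 ten-membered epoxy alcohol; 26 angelic acid
Product: 28 (1R,2R,4E,8S,9S,10R)-9-(acetyloxy)-1,5-dimethyl-8-(propan-2-yl)-11-oxabicyclo[8.1.0]undec-4-en-2-yl (2Z)-2-methylbut-2-enoate (target), via mixed anhydride 27 (not isolated)
Conditions: 26, 2,4,6-trichlorobenzoyl chloride, Et3N, toluene, rt; then 25, DMAP, toluene, rt → 40 °C
Reagents that add atoms: none
Why: Yamaguchi esterification through the mixed anhydride acylates the hindered C1 alcohol under mild, non-acidic conditions that keep the (Z)-enoate geometry and the acid-sensitive epoxy-germacrene intact.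

## Compound list

1 | 3-methylbut-2-en-1-ol (prenol) | CC(C)=CCO | starting material
2 | sodium 3-methylbut-2-en-1-olate | CC(C)=CC[O-].[Na+] | intermediate
3 | 1-methoxy-4-{[(3-methylbut-2-en-1-yl)oxy]methyl}benzene | CC(C)=CCOCc1ccc(OC)cc1 | intermediate
4 | (2E)-4-[(4-methoxybenzyl)oxy]-2-methylbut-2-en-1-ol | OC/C(C)=C/COCc1ccc(OC)cc1 | intermediate
5 | (2E)-4-[(4-methoxybenzyl)oxy]-2-methylbut-2-enal | O=C/C(C)=C/COCc1ccc(OC)cc1 | intermediate
6 | 4,4,5,5-tetramethyl-2-(propa-1,2-dien-1-yl)-1,3,2-dioxaborolane (allenylboronic acid pinacol ester) | C=C=CB1OC(C)(C)C(C)(C)O1 | starting material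
7 | 4,4,5,5-tetramethyl-1,3,2-dioxaborolan-2-yl (borate) ester of 8 | C#CC[C@@H](OB1OC(C)(C)C(C)(C)O1)/C(C)=C/COCc1ccc(OC)cc1 | intermediate
8 | (4R,5E)-7-[(4-methoxybenzyl)oxy]-5-methylhept-5-en-1-yn-4-ol | C#CC[C@@H](O)/C(C)=C/COCc1ccc(OC)cc1 | intermediate
9 | tert-butyl{[(4R,5E)-7-[(4-methoxybenzyl)oxy]-5-methylhept-5-en-1-yn-4-yl]oxy}dimethylsilane | C#CC[C@@H](O[Si](C)(C)C(C)(C)C)/C(C)=C/COCc1ccc(OC)cc1 | intermediate
10 | lithium acetylide of 9 (lithium on the terminal alkyne carbon) | [Li]C#CC[C@@H](O[Si](C)(C)C(C)(C)C)/C(C)=C/COCc1ccc(OC)cc1 | intermediate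
11 | tert-butyl{[(2E,4R)-1-[(4-methoxybenzyl)oxy]-3-methyloct-2-en-6-yn-4-yl]oxy}dimethylsilane | CC#CC[C@@H](O[Si](C)(C)C(C)(C)C)/C(C)=C/COCc1ccc(OC)cc1 | intermediate
12 | chloridobis(cyclopentadienyl)zirconium (E)-alkenyl complex of 11 (zirconium on C4, cis to the new C3–H) | C/C(=C\C[C@@H](O[Si](C)(C)C(C)(C)C)/C(C)=C/COCc1ccc(OC)cc1)[Zr](Cl)(C1C=CC=C1)C1C=CC=C1 | intermediate
13 | tert-butyl{[(2E,4R,6E)-7-iodo-1-[(4-methoxybenzyl)oxy]-3-methylocta-2,6-dien-4-yl]oxy}dimethylsilane | C/C(I)=C\C[C@@H](O[Si](C)(C)C(C)(C)C)/C(C)=C/COCc1ccc(OC)cc1 | intermediate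
14 | (2E,4R,6E)-4-[(tert-butyldimethylsilyl)oxy]-7-iodo-3-methylocta-2,6-dien-1-ol | C/C(I)=C\C[C@@H](O[Si](C)(C)C(C)(C)C)/C(C)=C/CO | intermediate
15 | (2E,4R,6E)-4-[(tert-butyldimethylsilyl)oxy]-7-iodo-3-methylocta-2,6-dienal | C/C(I)=C\C[C@@H](O[Si](C)(C)C(C)(C)C)/C(C)=C/C=O | intermediate
16 | 4-methylpenta-1,3-diene | CC(C)=CC=C | starting material
17 | 4,4,5,5-tetramethyl-1,3,2-dioxaborolane (pinacolborane) | [H]B1OC(C)(C)C(C)(C)O1 | starting material
18 | 4,4,5,5-tetramethyl-2-[(2Z)-4-methylpent-2-en-1-yl]-1,3,2-dioxaborolane | CC(C)/C=C\CB1OC(C)(C)C(C)(C)O1 | intermediate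
19 | 4,4,5,5-tetramethyl-1,3,2-dioxaborolan-2-yl (borate) ester of 20 | C/C(I)=C\C[C@@H](O[Si](C)(C)C(C)(C)C)/C(C)=C/[C@@H](OB1OC(C)(C)C(C)(C)O1)[C@@H](C=C)C(C)C | intermediate
20 | (3R,4S,5E,7R,9E)-7-[(tert-butyldimethylsilyl)oxy]-10-iodo-6-methyl-3-(propan-2-yl)undeca-1,5,9-trien-4-ol | C/C(I)=C\C[C@@H](O[Si](C)(C)C(C)(C)C)/C(C)=C/[C@@H](O)[C@@H](C=C)C(C)C | intermediate
21 | (3R,4S,5E,7R,9E)-7-[(tert-butyldimethylsilyl)oxy]-10-iodo-6-methyl-3-(propan-2-yl)undeca-1,5,9-trien-4-yl acetate | C/C(I)=C\C[C@@H](O[Si](C)(C)C(C)(C)C)/C(C)=C/[C@@H](OC(C)=O)[C@@H](C=C)C(C)C | intermediate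
22 | (3R,4S,5E,7R,9E)-7-hydroxy-10-iodo-6-methyl-3-(propan-2-yl)undeca-1,5,9-trien-4-yl acetate | C/C(I)=C\C[C@@H](O)/C(C)=C/[C@@H](OC(C)=O)[C@@H](C=C)C(C)C | intermediate
23 | (1S,2R)-1-{(2R,3R)-3-[(1R,3E)-1-hydroxy-4-iodopent-3-en-1-yl]-3-methyloxiran-2-yl}-2-(propan-2-yl)but-3-en-1-yl acetate | C/C(I)=C\C[C@@H](O)[C@@]1(C)O[C@@H]1[C@@H](OC(C)=O)[C@@H](C=C)C(C)C | intermediate
24 | 23 carrying a 9-borabicyclo[3.3.1]nonan-9-yl group on C5 (hydroborated vinyl) and on the C1 oxygen | C/C(I)=C\C[C@@H](OB2C3CCCC2CCC3)[C@@]1(C)O[C@@H]1[C@@H](OC(C)=O)[C@@H](CCB4C5CCCC4CCC5)C(C)C | intermediate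
25 | (1R,2R,4E,8S,9S,10R)-2-hydroxy-1,5-dimethyl-8-(propan-2-yl)-11-oxabicyclo[8.1.0]undec-4-en-9-yl acetate (locants as in the target) | O[C@@H]1C/C=C(\C)CC[C@@H](C(C)C)[C@H](OC(C)=O)[C@H]2O[C@@]21C | intermediate
26 | (2Z)-2-methylbut-2-enoic acid (angelic acid) | C/C=C(/C)C(=O)O | starting material
27 | (2Z)-2-methylbut-2-enoic 2,4,6-trichlorobenzoic anhydride | C/C=C(/C)C(=O)OC(=O)c1c(Cl)cc(Cl)cc1Cl | intermediate
28 | (1R,2R,4E,8S,9S,10R)-9-(acetyloxy)-1,5-dimethyl-8-(propan-2-yl)-11-oxabicyclo[8.1.0]undec-4-en-2-yl (2Z)-2-methylbut-2-enoate | C/C=C(/C)C(=O)O[C@@H]1C/C=C(\C)CC[C@@H](C(C)C)[C@H](OC(C)=O)[C@H]2O[C@@]21C | target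

## Step count and risks

Total step count: 15. Longest linear sequence: 14 steps (steps 1–8 and 10–15; step 9 is a one-step side branch).

The three steps most likely to fail:

1. Step 14 (the new macrocyclisation). Risks are oligomerisation, β-hydride elimination or protodeiodination, and the strain of the ten-membered (E)-ring. The fallback uses known chemistry, sets out from 23 and comes back at 25. Stille coupling of 23 with Bu3SnCH=CH2 (Pd(PPh3)4, CuI, DMF, 40 °C) replaces iodine by vinyl with retention and gives the triene F1. Ring-closing metathesis with the second-generation Grubbs catalyst RuCl2(=CHPh)(PCy3)(H2IMes) in toluene at 80 °C and 0.5 mM joins the two vinyl groups and gives the cyclic diene F2 (the geometry of the new C5=C6 bond does not matter). Diimide (2-nitrobenzenesulfonohydrazide, Et3N, CH2Cl2, rt) then saturates only the disubstituted C5=C6 bond and gives 25.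

2. Step 10 (allylboration with a hindered γ-branched (Z)-allylboronate). Risks are slow reaction and eroded syn selectivity or ee. The fallback sets out from 15 and comes back at 20. (S)-4-Benzyl-1,3-oxazolidin-2-one is acylated (n-BuLi, 3-methylbutanoyl chloride, THF, −78 °C) to the imide F3. Its dibutylboron (Z)-enolate (Bu2BOTf, Et3N, CH2Cl2, −78 → 0 °C) adds to 15 in an Evans syn-aldol reaction under auxiliary control and gives the aldol adduct F4. TESOTf and 2,6-lutidine give the silyl ether F5, and LiBH4 in THF/MeOH removes the auxiliary to give the primary alcohol F6. Dess–Martin periodinane gives the aldehyde F7, and Wittig methylenation with Ph3P=CH2 gives the alkene F8. PPTS in MeOH at 0 °C removes the triethylsilyl group selectively and returns 20.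

3. Step 15 (angeloylation of the hindered C1 alcohol). Risks are low conversion and isomerisation of the angelate to the tiglate. The fallback sets out from 25 and comes back at 28. Esterification of 25 with but-2-ynoic acid (DCC, DMAP, CH2Cl2) gives the butynoate F9. Syn hydrostannation with Bu3SnH catalysed by Pd(PPh3)4 in THF puts tin on the α-carbon and gives the stannane F10. Stille methylation (MeI, Pd2(dba)3, tri(2-furyl)phosphine, CuI, DMF) replaces tin by methyl with retention and gives 28, with the Z geometry fixed by the syn addition and not by the esterification conditions.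

## Further compounds

F1 | step 14 | (1S,2R)-1-{(2R,3R)-3-[(1R,3E)-1-hydroxy-4-methylhexa-3,5-dien-1-yl]-3-methyloxiran-2-yl}-2-(propan-2-yl)but-3-en-1-yl acetate | C=C/C(C)=C/C[C@@H](O)[C@@]1(C)O[C@@H]1[C@@H](OC(C)=O)[C@@H](C=C)C(C)C
F2 | step 14 | (1R,2R,4E,6Z,8R,9S,10R)-2-hydroxy-1,5-dimethyl-8-(propan-2-yl)-11-oxabicyclo[8.1.0]undeca-4,6-dien-9-yl acetate | O[C@@H]1C/C=C(\C)/C=C\[C@@H](C(C)C)[C@H](OC(C)=O)[C@H]2O[C@@]21C
F3 | step 10 | (4S)-4-benzyl-3-(3-methylbutanoyl)-1,3-oxazolidin-2-one | CC(C)CC(=O)N1[C@@H](Cc2ccccc2)COC1=O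
F4 | step 10 | (4S)-4-benzyl-3-[(2S,3R,4E,6R,8E)-6-[(tert-butyldimethylsilyl)oxy]-3-hydroxy-9-iodo-5-methyl-2-(propan-2-yl)deca-4,8-dienoyl]-1,3-oxazolidin-2-one | C/C(I)=C\C[C@@H](O[Si](C)(C)C(C)(C)C)/C(C)=C/[C@@H](O)[C@H](C(C)C)C(=O)N1[C@@H](Cc2ccccc2)COC1=O
F5 | step 10 | (4S)-4-benzyl-3-[(2S,3R,4E,6R,8E)-6-[(tert-butyldimethylsilyl)oxy]-9-iodo-5-methyl-2-(propan-2-yl)-3-[(triethylsilyl)oxy]deca-4,8-dienoyl]-1,3-oxazolidin-2-one | C/C(I)=C\C[C@@H](O[Si](C)(C)C(C)(C)C)/C(C)=C/[C@@H](O[Si](CC)(CC)CC)[C@H](C(C)C)C(=O)N1[C@@H](Cc2ccccc2)COC1=O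
F6 | step 10 | (2R,3R,4E,6R,8E)-6-[(tert-butyldimethylsilyl)oxy]-9-iodo-5-methyl-2-(propan-2-yl)-3-[(triethylsilyl)oxy]deca-4,8-dien-1-ol | C/C(I)=C\C[C@@H](O[Si](C)(C)C(C)(C)C)/C(C)=C/[C@@H](O[Si](CC)(CC)CC)[C@H](C(C)C)CO
F7 | step 10 | (2S,3R,4E,6R,8E)-6-[(tert-butyldimethylsilyl)oxy]-9-iodo-5-methyl-2-(propan-2-yl)-3-[(triethylsilyl)oxy]deca-4,8-dienal | C/C(I)=C\C[C@@H](O[Si](C)(C)C(C)(C)C)/C(C)=C/[C@@H](O[Si](CC)(CC)CC)[C@H](C(C)C)C=O
F8 | step 10 | (3R,4S,5E,7R,9E)-7-[(tert-butyldimethylsilyl)oxy]-10-iodo-6-methyl-3-(propan-2-yl)-4-[(triethylsilyl)oxy]undeca-1,5,9-triene (triethylsilyl ether of 20) | C/C(I)=C\C[C@@H](O[Si](C)(C)C(C)(C)C)/C(C)=C/[C@@H](O[Si](CC)(CC)CC)[C@H](C(C)C)C=C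
F9 | step 15 | (1R,2R,4E,8S,9S,10R)-9-(acetyloxy)-1,5-dimethyl-8-(propan-2-yl)-11-oxabicyclo[8.1.0]undec-4-en-2-yl but-2-ynoate | CC#CC(=O)O[C@@H]1C/C=C(\C)CC[C@@H](C(C)C)[C@H](OC(C)=O)[C@H]2O[C@@]21C
F10 | step 15 | (1R,2R,4E,8S,9S,10R)-9-(acetyloxy)-1,5-dimethyl-8-(propan-2-yl)-11-oxabicyclo[8.1.0]undec-4-en-2-yl (2E)-2-(tributylstannyl)but-2-enoate | C/C=C(/[Sn](CCCC)(CCCC)CCCC)C(=O)O[C@@H]1C/C=C(\C)CC[C@@H](C(C)C)[C@H](OC(C)=O)[C@H]2O[C@@]21C
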